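## Structural features

The target is a furanoheliangolide: a ten-membered carbocycle (C1–C10) in which an oxygen atom joins C3 to C10, so that C10, C1, C2, C3 and this oxygen form a 3(2H)-furanone (C1 ketone, C2=C3 enol-ether alkene). A cis-fused α-methylene-γ-butyrolactone sits on C6–C7 (C6–O, C7–C11, C12 carbonyl, C13 methylene; H6 and H7 syn). A Z trisubstituted C4=C5 alkene (methyl on C4) links the lactone carbinol to the furanone as a cross-conjugated dienone. Five contiguous stereocentres run from C6 to C10: C8 bears a methacrylate, C9 an acetate, and C10 is fully substituted (methyl, ring oxygen). If the C7–C10 segment is folded into a six-membered ring, the C7 chain, both oxygens on C8 and C9 and the C10 methyl lie on one face and the C10 oxygen on the other. Fragile features are the two Michael acceptors (exo-methylene lactone, methacrylate), the base-sensitive vinylogous ester, the allylic C6–O bond, the vicinal C8/C9 esters (acyl migration, 6,12 to 8,12 lactone translocation once C8–OH is free) and C7, which is epimerisable whenever C6 is a ketone. The real difficulty is the strained, oxygen-bridged ten-membered ring with its Z alkene, combined with a contiguous oxygenated array whose two secondary hydroxyls must be acylated differently. The route exploits the fact that C1 (ketone) and C6 (carbinol, one reduction away from a ketone) stand 1,6 across the carbocycle: they are the two carbonyls of a cleaved ring-fusion alkene. The C1–C6 half, with oxygen on C3 and methyl on C4, maps onto an o-methylanisole ring (ring A), and the C7–C10 half onto the saturated ring of a tetralin.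

## Logic of the disconnections

33 back to 31 (through 32): the two ester C–O bonds on O8 and O9 are cut first because they are the most labile groups and would survive neither enolate chemistry nor dissolving metal. This leaves a diol. The forward steps must tell the C8 hydroxyl (next to a CH) from the C9 hydroxyl (next to the fully substituted C10), so the bulkier acyl group goes on first and onto the more accessible oxygen.

31 back to 27 (through 30): the C11=C13 bond is removed and the diol is tied up as an isopropylidene acetal. This takes out a Michael acceptor and both free hydroxyls. The forward methylenation needs a lactone enolate, which is why no ester or free OH may be present at that point.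

27 back to 25: the lactone O6–C12 bond and the C6–H bond are cut, giving a C6 ketone and a C12 ester. C6 is thereby reduced to a prochiral carbonyl. The forward hydride addition must put H6 syn to H7.

25 back to 24: the C4=C5 π bond is removed. The demand is a dehydrogenation that goes toward C5/C4 and not toward C7, and that gives the Z alkene.

24 back to 22 (through 23): the O–C3 bond of the furanone is cut, and the C1 and C6 carbonyl carbons are reconnected as a tetrasubstituted alkene. The bridged ten-membered ring and the heterocycle collapse into two fused six-membered rings with no new stereocentre. The forward cleavage must be chemoselective, stay neutral to weakly acidic (C7), and find the C9 oxygen masked so that only the C10 hydroxyl can cyclise.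

22 back to 19 (through 21 and 20): ring A is re-aromatised to the anisole, and the ester is taken back to the acid. All stereochemistry then sits on a tetralin. The forward reduction needs a carboxylate (an ester would be reduced), the C10 oxygen as an alkoxide (to keep the benzylic C–O bond), and protonation at C2 and C5.

19 back to 17 (through 18): the acetal and the C12 carboxyl are exchanged for a C8–O–C12 lactone. This is the form in which the C8 oxygen can be delivered from the side chain. The forward step must open a stable lactone, which is done by trapping the diol as it is released.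

17 back to 13 (through 16, 15 and 14): the C8–O and C9–O bonds are cut back to the C8=C9 alkene. A direct cis-dihydroxylation would have to enter on the face that carries both the C7 chain and the C10 methyl, against the steric bias. Instead, C8–O comes from the chain carboxyl (necessarily cis to the chain) after a hydroxyl-directed epoxidation, and C9 is corrected by oxidation and reduction. The demands are α-face epoxidation and α-face hydride delivery.

13 back to 7 and 9 (through 12, 10 and 8): the C10–CH3 bond and the C8=C9 π bond are cut, leaving a tetralone. The alkene can only be made after C10 is quaternary, because a C8=C9 enone would tautomerise to a naphthol. The forward sequence relays C7 to C9 (selenium) and C9 to C10 (methyl addition).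

7 back to 5 (through 6): the aryl–acyl bond C1–C10 is cut. The forward acylation must use the C10 carboxyl only, which is why the two esters of 5 are different.

5 back to 3 and 4: the aryl–C7 bond is cut. This is the only stereocentre made under catalyst control, and all others derive from it.

3 back to 1 and 2: the C7=C11 alkene is cut by metathesis into two commercial esters.

## Other disconnections considered

Alternative 1: The cut is the C6–C7 bond, taken apart as a retro-[3,3] shift that re-forms C4–C9. The oxygen-bridged cyclodecenone A2 goes back to the tertiary alcohol A1, a 7-oxanorbornane in which C4 and C9 carry an (E)-alkoxyvinyl and an (E)-dienyl group on the exo face. Forward, the potassium alkoxide of A1 (KH, 18-crown-6, THF) would undergo an anionic oxy-Cope rearrangement through a boat array and give A2 after protonation of the enolate.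
- In its favour: one pericyclic step makes C6–C7, expands the ring, delivers the Z C4=C5 alkene and fixes C6 and C7 from alkene geometry; the bridging oxygen is present from the start. On the C4–C6 region this is better than the chosen plan, which needs a dehydrogenation and a hydride reduction on the macrocycle.
- Against it here: A1 has two adjacent fully substituted carbons, a geometrically pure enol ether and a diene, and would have to come from a reversible furan Diels–Alder reaction. Both alkenyl groups must fold over the oxygen bridge in the transition state. A2 still lacks the C8 oxygen, has C9 as a ketone, C2–C3 saturated and C12 at the ether level, so hydroxylation, reduction, dehydrogenation and allylic oxidation would all follow on a strained ring.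
- Comparison: structurally the alternative is stronger at C4–C7 and weaker at C8–C10, which the chosen plan sets on a rigid tetralin. Mechanistically both avoid a macrocyclisation and are equal there, but a strongly basic rearrangement is less forgiving than a neutral ozonolysis. In step economy, the access to A1 plus the end-game from A2 should not be shorter than the 21 steps of the chosen plan.

Alternative 2: The cut is the C2–C3 and C1–O pair of bonds of an isoxazole that stands for the furanone. The isoxazole-bridged lactone A5 goes back to the nitrile oxide A4 and to the acyclic aldoxime A3, which carries a terminal alkyne on C10. Forward, A3 would be oxidised (NaOCl, CH2Cl2/H2O, high dilution) to A4, whose dipole adds to the alkyne so that the carbocycle and the heterocycle close together to A5. N–O cleavage (Mo(CO)6), hydrolysis and cyclodehydration would then give the furanone.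
- In its favour: all stereocentres from C6 to C10, the lactone and the Z alkene are made on an open chain, the route is convergent, and the isoxazole is a robust mask of the 1,3-dicarbonyl. Having C4=C5 and the lactone in place before ring formation is better than the chosen plan, and the latent-diketone idea is its equal.
- Against it here: the ring closure must form a ten-membered ring in which a seven-atom chain bridges the 3- and 5-positions of the isoxazole. That is strained and entropically costly, so dimerisation of A4 competes. The conjugated Z alkene of A4 may isomerise, and the reductive N–O cleavage must later spare a lactone and a dienone.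
- Comparison: structurally the alternative handles C4–C7 better. Mechanistically the chosen plan is safer, because it creates the medium ring by cutting a bond instead of closing one. In step economy the alternative could be the shorter in longest linear sequence, provided the cyclisation works at all.

Alternative 3: The cut is the C7–C8 bond. The 8-hydroxy-9-oxo methylene lactone A7 goes back to the thirteen-membered cyclic ether A6, in which O8 is bonded to C13 of a butenolide. Forward, the C9 ketone of A6 would be enolised (LiN(SiMe3)2, THF, −78 °C) and C8 would attack C7 in a [2,3]-Wittig shift while the C13–O bond breaks, contracting the ring to A7.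
- In its favour: one step makes C7–C8, both stereocentres, the exo-methylene group and a free C8 hydroxyl beside a C9 ketone. The automatic differentiation of C8 and C9 and the built-in methylene group are better than the chosen plan, which needs a separate methylenation and a regioselective acylation.
- Against it here: the base meets a butenolide with an acidic C6–H. The sense of induction at C7 and C8 in a transannular shift is hard to predict. A [1,2]-shift or a Michael/elimination path can compete. The contraction builds the ring strain in the C–C bond-forming step, A6 itself needs a macrocyclic ether closure, and the C9 ketone of A7 must afterwards be reduced selectively next to an exo-methylene lactone.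
- Comparison: structurally the alternative is superior for the C8/C9/C13 functional pattern and inferior for stereocontrol. Mechanistically the chosen plan relies on reactions of known sense on a six-membered ring. In step economy the end-game of the alternative would be shorter, but its macrocyclic precursor would not be.

Key step: step 15

Remarks on the chemistry (assumptions):
- Germacrane numbering (C1–C15) is used for every ring compound; in the tetralin series β is the ring face that carries the C7 CH2CO2R chain and α the opposite face.
- tert-Butyl pent-4-enoate (2) is taken to be a commercial ester; it replaces a second methyl ester so that only the C10 carboxyl can acylate the arene.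
- (R)-BINAP is assumed to be the ligand enantiomer that delivers the aryl group to the 2Re face of the E-enoate 3; if the sense of induction is the opposite, the mirror-image ligand is used.
- C4 in 21–24 and selenium in 11 are stereochemical mixtures without consequence.

## Route

Step 1
Reactants: 1 methyl acrylate; 2 tert-butyl pent-4-enoate
Product: 3 6-tert-butyl 1-methyl (2E)-hex-2-enedioate
Conditions: RuCl2(=CHPh)(H2IMes)(PCy3) (second-generation Grubbs catalyst, 2 mol %), 1 (3 equiv), CH2Cl2, 40 °C
Reagents that add atoms: none
Why: Olefin cross-metathesis between a terminal alkene and an acrylate, which is slow to homodimerise, should give the E cross-product selectively with ethene as the only co-product.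

Step 2
Reactants: 3 6-tert-butyl 1-methyl (2E)-hex-2-enedioate; 4 (4-methoxy-3-methylphenyl)boronic acid
Product: 5 6-tert-butyl 1-methyl (3S)-3-(4-methoxy-3-methylphenyl)hexanedioate
Conditions: Rh(acac)(C2H4)2 (3 mol %), (R)-BINAP (3.3 mol %), 4 (2.5 equiv), dioxane/H2O (10:1), 100 °C
Reagents that add atoms: none
Why: Hayashi–Miyaura rhodium-catalysed conjugate arylation: the aryl–rhodium species adds across the only conjugated alkene and the bisphosphine discriminates the enoate faces, so that aryl delivery to the 2Re face sets C7 as (3S); the remote tert-butyl ester is a spectator.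

Step 3
Reactants: 5 6-tert-butyl 1-methyl (3S)-3-(4-methoxy-3-methylphenyl)hexanedioate
Product: 7 methyl 2-[(1S)-6-methoxy-7-methyl-4-oxo-1,2,3,4-tetrahydronaphthalen-1-yl]acetate, via mono-acid 6 (not isolated)
Conditions: CF3CO2H/CH2Cl2 (1:3), 0 °C to rt; evaporate; P2O5/MeSO3H (Eaton's reagent), rt
Reagents that add atoms: none
Why: Acidolysis frees only the C10 carboxyl (the methyl ester is stable), so the Friedel–Crafts acylation can only close the six-membered ketone; it should go to the ring carbon para to the methyl group and not to the hindered carbon between chain and methyl. The benzylic stereocentre is not involved.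

Step 4
Reactants: 7 methyl 2-[(1S)-6-methoxy-7-methyl-4-oxo-1,2,3,4-tetrahydronaphthalen-1-yl]acetate
Product: 8 methyl 2-[6-methoxy-7-methyl-4-oxo-3-(phenylselanyl)-1,2,3,4-tetrahydronaphthalen-1-yl]acetate with C9 α-SePh (trans to the C7 chain)
Conditions: LiN(iPr)2 (1.1 equiv), THF, −78 °C; PhSeCl, −78 °C
Reagents that add atoms: benzeneselenenyl chloride, Cl[Se]c1ccccc1
Why: The aryl ketone is far more acidic than the ester, so one equivalent of amide base gives only the C9 enolate (α-selenenylation); PhSeCl should approach anti to the pseudoaxial C7 chain and give mainly the α selenide, the β epimer being separable and recyclable by base epimerisation.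

Step 5
Reactants: 8 the α-selenide; 9 methylmagnesium bromide
Product: 10 methyl 2-[4-hydroxy-6-methoxy-4,7-dimethyl-3-(phenylselanyl)-1,2,3,4-tetrahydronaphthalen-1-yl]acetate with C10 β-CH3 and α-OH, C9 α-SePh
Conditions: CeCl3 (anhydrous, 1.5 equiv), 9 (1.3 equiv), THF, −78 °C; NH4Cl (aq.)
Reagents that add atoms: none
Why: Organocerium 1,2-addition is fast for ketones at −78 °C, leaves the methyl ester alone and does not enolise the α-seleno ketone; attack anti to the C9–Se bond (the large α-substituent) places the new methyl β and the C10 hydroxyl α, that is trans to the C7 chain.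

Step 6
Reactants: 10 the β-hydroxy selenide
Product: 12 methyl 2-(4-hydroxy-6-methoxy-4,7-dimethyl-1,4-dihydronaphthalen-1-yl)acetate with C10 α-OH (trans to the C7 chain) and β-CH3, via selenoxide 11 (not isolated)
Conditions: H2O2 (30 %, 2.5 equiv), pyridine, CH2Cl2, 0 °C to rt
Reagents that add atoms: none
Why: Selenoxide syn-elimination can only take a hydrogen from C8 because C10 is fully substituted, which gives the C8=C9 alkene of a tertiary allylic alcohol; pyridine buffers the selenenic acid and protects the acid-sensitive carbinol.

Step 7
Reactants: 12 the allylic alcohol ester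
Product: 13 2-(4-hydroxy-6-methoxy-4,7-dimethyl-1,4-dihydronaphthalen-1-yl)acetic acid, stereocentres as in 12
Conditions: LiOH·H2O, THF/MeOH/H2O (3:1:1), 0 °C to rt; then HCl (1 M) to pH 4, 0 °C
Reagents that add atoms: lithium hydroxide, [Li+].[OH-]
Why: Saponification frees the carboxyl group that acts as the internal nucleophile in step 8; the C10 hydroxyl is trans to the chain and cannot lactonise.

Step 8
Reactants: 13 the allylic alcohol acid
Product: 15 tricyclic hydroxy lactone (C12–O–C8 γ-lactone cis-fused on the β face, C9 α-OH, C10 α-OH and β-CH3), via epoxy acid 14 (not isolated)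
Conditions: mCPBA (1.3 equiv), CH2Cl2, 0 °C to rt
Reagents that add atoms: 3-chloroperoxybenzoic acid, OOC(=O)c1cccc(Cl)c1
Why: Peracid epoxidation is directed to the α face by hydrogen bonding to the C10 hydroxyl and by the β methyl and chain. The β carboxyl then opens the epoxide at C8 from the rear in a 5-exo fashion (epoxy-lactonisation), which fixes C8–O cis to the C7 chain; C9 keeps an α hydroxyl for now.

Step 9
Reactants: 15 the hydroxy lactone
Product: 16 keto lactone (C9 ketone; C8–O lactone β; C10 α-OH and β-CH3)
Conditions: IBX (1.5 equiv), DMSO, rt
Reagents that add atoms: none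
Why: IBX oxidises the secondary C9 alcohol to the ketone without cleaving the vicinal diol and leaves the tertiary C10 alcohol untouched.

Step 10
Reactants: 16 the keto lactone
Product: 17 hydroxy lactone with C9 β-OH (cis to the C8 lactone oxygen; C10 α-OH and β-CH3)
Conditions: NaBH4, MeOH/CH2Cl2 (1:1), −40 °C
Reagents that add atoms: none
Why: Borohydride should add from the α face, which is the convex face of the cis-fused lactone, is anti to the β methyl on C10 and carries the C10 hydroxyl that can guide the reagent; the C9 hydroxyl thus ends up β. At −40 °C the lactone is not reduced.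

Step 11
Reactants: 17 the cis-hydroxy lactone
Product: 18 methyl 2-(C8,C9-O-isopropylidene-8β,9β,10α-trihydroxy tetralinyl)acetate, that is the aromatic ring-A analogue of 22
Conditions: Me2C(OMe)2/MeOH (4:1), camphorsulfonic acid (10 mol %), rt
Reagents that add atoms: 2,2-dimethoxypropane, COC(C)(C)OC; methanol, CO
Why: Acid-catalysed methanolysis of the γ-lactone is pulled to the open form because the liberated cis-8,9-diol is captured at once as the isopropylidene acetal (transacetalisation), a known way to turn hydroxy lactones into acetonide esters; the trans-disposed C10 hydroxyl stays free.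

Step 12
Reactants: 18 the acetonide ester
Product: 19 the corresponding acetonide carboxylic acid
Conditions: LiOH·H2O, THF/H2O (3:1), rt; then HCl (1 M) to pH 5, 0 °C
Reagents that add atoms: lithium hydroxide, [Li+].[OH-]
Why: Saponification: a methyl ester would be reduced by lithium in ammonia whereas a carboxylate is inert; the acetonide tolerates the basic hydrolysis and the mildly acidic work-up.

Step 13
Reactants: 19 the acetonide acid
Product: 21 hexahydronaphthalenone acid (C3 ketone, C1=C6 ring-fusion alkene, C4 epimers, C8/C9 acetonide, C10 carbinol), via enol ether 20 (not isolated)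
Conditions: Li (excess), NH3(l)/THF, −78 °C, then t-BuOH, −78 to −33 °C; NH4Cl; then (CO2H)2, THF/H2O, 0 °C to rt
Reagents that add atoms: water, O
Why: Birch reduction of the dilithium salt: the C10 alkoxide resists benzylic C–O hydrogenolysis, and protonation at the two unsubstituted, para-related ring carbons C2 and C5 leaves the C3=C4 enol ether and the tetrasubstituted C1=C6 alkene. Oxalic acid then hydrolyses only the enol ether to the β,γ-unsaturated C3 ketone without moving the ring-fusion alkene or opening the acetonide.

Step 14
Reactants: 21 the hexahydronaphthalenone acid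
Product: 22 methyl ester of 21 (hexahydronaphthalenone with C1=C6 ring-fusion alkene, C8/C9 acetonide, C10 carbinol, C4 epimers)
Conditions: Me3SiCHN2, MeOH/toluene (1:4), 0 °C
Reagents that add atoms: (trimethylsilyl)diazomethane, C[Si](C)(C)C=[N+]=[N-]
Why: Neutral O-methylation of the carboxylic acid by diazomethane generated from Me3SiCHN2 restores the ester without acid or base, so the β,γ-enone and the tertiary allylic alcohol are not disturbed.

Step 15
Reactants: 22 the hexahydronaphthalenone ester
Product: 24 ten-membered furanone 6-ketone (C1 ketone, C2=C3, O bridge C3–C10, C6 ketone, C4–C5 saturated, C8/C9 acetonide, methyl ester), via triketone 23 (not isolated)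
Conditions: O3, CH2Cl2/MeOH (5:1), −78 °C; Me2S, −78 °C to rt; then TsOH·H2O (5 mol %), CH2Cl2, rt
Reagents that add atoms: ozone, [O-][O+]=O
Why: Ozone adds as a 1,3-dipole to the only alkene of 22, the electron-rich tetrasubstituted C1=C6 bond; the primary ozonide cycloreverts to a ketone and a carbonyl oxide that methanol captures, and Me2S reduces the hydroperoxide so that both fusion carbons emerge as ketones in 23. The ten-membered ring therefore appears by cleavage of the bond shared by two six-membered rings, and no carbon–carbon bond has to be made across a medium ring. The closest known reactions are the ozonolysis of Birch-derived octalins with a ring-fusion alkene to cyclodecane-1,6-diones and the acid cyclodehydration of α'-hydroxy-1,3-diketones to 3(2H)-furanones. In 23 the C1/C3 diketone is largely enolised; with catalytic TsOH the tertiary C10 hydroxyl adds to the C3 carbonyl (5-exo-trig) and the hemiketal loses water to the vinylogous ester, which closes the furanone ring. No stereocentre is created; C8–C10 are untouched, and C7, now α to the C6 ketone and β to the C8 oxygen, should keep its configuration because the sequence stays neutral to weakly acidic and base is excluded. Chemoselectivity rests on the absence of any other π bond that ozone attacks at −78 °C (the enol ether of 20 was hydrolysed beforehand), and the allylic C10 oxygen should steer the carbonyl oxide to C6, so C1–C10 fragmentation is not expected. Regioselectivity of the cyclodehydration is secured by the substrate: the C9 oxygen is tied in the acetonide and cannot form a pyranone, addition of the C10 hydroxyl to C6 gives only a reversible six-membered hemiketal, and once C3 is a vinylogous ester a furan synthesis from the C3/C6 1,4-diketone is switched off. C4 remains an epimer mixture, which step 16 erases.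

Step 16
Reactants: 24 the furanone 6-ketone
Product: 25 (4Z)-enone: the C4=C5 alkene conjugated to the C6 ketone and to the furanone, other centres as in 24
Conditions: IBX (3 equiv), DMSO/fluorobenzene (1:2), 70 °C
Reagents that add atoms: none
Why: IBX dehydrogenation of ketones runs through the enol; enolisation of the C6 ketone toward the C5 methylene and vinylogous enolisation of the furanone at C4 both lead to the same doubly conjugated C4=C5 alkene, while the hindered tertiary C7 enolises more slowly. The Z isomer is expected because an E alkene next to the bridging furanone would be badly strained in the ten-membered ring.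

Step 17
Reactants: 25 the Z-enone
Product: 27 6,12-lactone acetonide (cis-fused γ-lactone, H6 syn to H7, Z C4=C5, furanone, C8/C9 acetonide), via hydroxy ester 26 (not isolated)
Conditions: NaBH4, CeCl3·7H2O, MeOH, −78 °C; then pyridinium p-toluenesulfonate (cat.), toluene, 40 °C
Reagents that add atoms: none
Why: Luche reduction gives 1,2-reduction of the enone and spares the less electrophilic vinylogous ester carbonyl C1. Hydride should come from the outer face, anti to the C7–C8 ring bond (C8 as the large α-substituent), which places H6 syn to H7; the hydroxy ester then closes to the cis-fused γ-lactone under mild acid.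

Step 18
Reactants: 27 the lactone acetonide
Product: 30 α-methylene lactone acetonide (C11=C13), via Mannich base 28 (not isolated), via ammonium iodide 29 (not isolated)
Conditions: LiN(iPr)2 (1.2 equiv), THF, −78 °C; CH2=NMe2+ I−, −78 °C to rt; MeI, MeOH, rt; NaHCO3 (aq.), CH2Cl2, rt
Reagents that add atoms: N,N-dimethylmethyleneiminium iodide (Eschenmoser's salt), C=[N+](C)C.[I-]
Why: Kinetic deprotonation of the lactone at C11 and Mannich reaction with Eschenmoser's salt, followed by N-methylation and E1cB loss of trimethylamine, is the standard α-methylenation of γ-lactones; C11 is the only sp3 carbon α to a carbonyl that bears hydrogen.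

Step 19
Reactants: 30 the α-methylene lactone acetonide
Product: 31 8,9-diol (target skeleton with free C8 and C9 hydroxyls)
Conditions: CF3CO2H/H2O (9:1), CH2Cl2, 0 °C
Reagents that add atoms: none
Why: Acid hydrolysis of the isopropylidene acetal; the exo-methylene lactone and the vinylogous ester are stable to aqueous acid at 0 °C for the short time needed.

Step 20
Reactants: 31 the 8,9-diol
Product: 32 8-O-methacrylate with free C9 hydroxyl
Conditions: methacrylic anhydride (1.1 equiv), Et3N, DMAP (cat.), CH2Cl2, −20 °C
Reagents that add atoms: methacrylic anhydride, CC(=C)C(=O)OC(=O)C(C)=C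
Why: DMAP-catalysed acylation with a limiting amount of anhydride at low temperature should take the more accessible C8 hydroxyl, because the C9 hydroxyl is flanked by the fully substituted C10; low temperature limits acyl migration and lactone translocation.

Step 21
Reactants: 32 the 8-O-methacrylate
Product: 33 CNP0365569.3 (8-O-methacryloyl-9-O-acetyl furanoheliangolide, the target)
Conditions: Ac2O, pyridine, DMAP (cat.), CH2Cl2, 0 °C to rt
Reagents that add atoms: acetic anhydride, CC(=O)OC(C)=O
Why: Acetylation of the remaining hindered C9 hydroxyl under nucleophilic catalysis completes the target; no stereocentre is touched.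

## Compound list

1 | methyl acrylate | C=CC(=O)OC | starting material
2 | tert-butyl pent-4-enoate | C=CCCC(=O)OC(C)(C)C | starting material
3 | 6-tert-butyl 1-methyl (2E)-hex-2-enedioate | COC(=O)/C=C/CCC(=O)OC(C)(C)C | intermediate
4 | (4-methoxy-3-methylphenyl)boronic acid | COc1ccc(B(O)O)cc1C | starting material
5 | 6-tert-butyl 1-methyl (3S)-3-(4-methoxy-3-methylphenyl)hexanedioate | COC(=O)C[C@H](CCC(=O)OC(C)(C)C)c1ccc(OC)c(C)c1 | intermediate
6 | (4S)-6-methoxy-4-(4-methoxy-3-methylphenyl)-6-oxohexanoic acid (not isolated) | COC(=O)C[C@H](CCC(=O)O)c1ccc(OC)c(C)c1 | intermediate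
7 | methyl 2-[(1S)-6-methoxy-7-methyl-4-oxo-1,2,3,4-tetrahydronaphthalen-1-yl]acetate | COC(=O)C[C@@H]1CCC(=O)c2cc(OC)c(C)cc12 | intermediate
8 | C9 α-phenylselanyl tetralone ester (SePh trans to the C7 chain) | COC(=O)C[C@@H]1C[C@@H]([Se]c3ccccc3)C(=O)c2cc(OC)c(C)cc12 | intermediate
9 | methylmagnesium bromide | C[Mg]Br | starting material
10 | β-hydroxy selenide (C10 β-CH3, α-OH; C9 α-SePh) | COC(=O)C[C@@H]1C[C@@H]([Se]c3ccccc3)[C@@](C)(O)c2cc(OC)c(C)cc12 | intermediate
11 | selenoxide of 10 (not isolated) | COC(=O)C[C@@H]1C[C@@H]([Se](=O)c3ccccc3)[C@@](C)(O)c2cc(OC)c(C)cc12 | intermediate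
12 | methyl 2-(4-hydroxy-6-methoxy-4,7-dimethyl-1,4-dihydronaphthalen-1-yl)acetate, C10 α-OH trans to the C7 chain | COC(=O)C[C@@H]1C=C[C@@](C)(O)c2cc(OC)c(C)cc12 | intermediate
13 | carboxylic acid of 12 | OC(=O)C[C@@H]1C=C[C@@](C)(O)c2cc(OC)c(C)cc12 | intermediate
14 | 8,9-α-epoxy acid, epoxide cis to the C10 hydroxyl (not isolated) | OC(=O)C[C@@H]1[C@H]2O[C@H]2[C@@](C)(O)c2cc(OC)c(C)cc12 | intermediate
15 | tricyclic 8,12-lactone with C9 α-OH and C10 α-OH | O=C1C[C@@H]2[C@H](O1)[C@@H](O)[C@@](C)(O)c3cc(OC)c(C)cc32 | intermediate
16 | tricyclic 8,12-lactone with C9 ketone | O=C1C[C@@H]2[C@H](O1)C(=O)[C@@](C)(O)c3cc(OC)c(C)cc32 | intermediate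
17 | tricyclic 8,12-lactone with C9 β-OH (cis to O8) and C10 α-OH | O=C1C[C@@H]2[C@H](O1)[C@H](O)[C@@](C)(O)c3cc(OC)c(C)cc32 | intermediate
18 | tetralin 8β,9β-acetonide methyl ester, C10 α-OH | COC(=O)C[C@@H]1[C@@H]2OC(C)(C)O[C@@H]2[C@@](C)(O)c2cc(OC)c(C)cc12 | intermediate
19 | tetralin 8β,9β-acetonide carboxylic acid, C10 α-OH | OC(=O)C[C@@H]1[C@@H]2OC(C)(C)O[C@@H]2[C@@](C)(O)c2cc(OC)c(C)cc12 | intermediate
20 | Birch product: C3 methyl enol ether, C1=C6 and C3=C4 diene, acid (not isolated) | OC(=O)C[C@H]1C2=C(CC(OC)=C(C)C2)[C@](C)(O)[C@H]2OC(C)(C)O[C@@H]12 | intermediate
21 | hexahydronaphthalenone acid (C3 ketone, C1=C6 alkene, C4 epimers) | OC(=O)C[C@H]1C2=C(CC(=O)C(C)C2)[C@](C)(O)[C@H]2OC(C)(C)O[C@@H]12 | intermediate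
22 | hexahydronaphthalenone methyl ester with C1=C6 ring-fusion alkene (C8/C9 acetonide, C10 carbinol, C4 epimers) | COC(=O)C[C@H]1C2=C(CC(=O)C(C)C2)[C@](C)(O)[C@H]2OC(C)(C)O[C@@H]12 | intermediate
23 | cyclodecane-1,3,6-trione with C10 hydroxyl (not isolated) | COC(=O)C[C@H]1C(=O)CC(C)C(=O)CC(=O)[C@](C)(O)[C@H]2OC(C)(C)O[C@@H]12 | intermediate
24 | ten-membered furanone 6-ketone (C4–C5 saturated, C4 epimers) | COC(=O)C[C@H]1C(=O)CC(C)C2=CC(=O)[C@](C)(O2)[C@H]2OC(C)(C)O[C@@H]12 | intermediate
25 | ten-membered furanone (4Z)-en-6-one | COC(=O)C[C@H]1C(=O)/C=C(/C)C2=CC(=O)[C@](C)(O2)[C@H]2OC(C)(C)O[C@@H]12 | intermediate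
26 | C6 hydroxy ester, H6 syn to H7 (not isolated) | COC(=O)C[C@H]1[C@@H](O)/C=C(/C)C2=CC(=O)[C@](C)(O2)[C@H]2OC(C)(C)O[C@@H]12 | intermediate
27 | cis-fused 6,12-lactone acetonide | CC1(C)O[C@H]2[C@H]3CC(=O)O[C@H]3/C=C(/C)C3=CC(=O)[C@](C)(O3)[C@H]2O1 | intermediate
28 | C11 dimethylaminomethyl lactone (not isolated) | CC1(C)O[C@H]2[C@H]3C(CN(C)C)C(=O)O[C@H]3/C=C(/C)C3=CC(=O)[C@](C)(O3)[C@H]2O1 | intermediate
29 | C11 trimethylammoniomethyl lactone iodide (not isolated) | CC1(C)O[C@H]2[C@H]3C(C[N+](C)(C)C)C(=O)O[C@H]3/C=C(/C)C3=CC(=O)[C@](C)(O3)[C@H]2O1.[I-] | intermediate
30 | α-methylene 6,12-lactone acetonide | CC1(C)O[C@H]2[C@H]3C(=C)C(=O)O[C@H]3/C=C(/C)C3=CC(=O)[C@](C)(O3)[C@H]2O1 | intermediate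
31 | α-methylene lactone 8,9-diol | O[C@H]1[C@H]2C(=C)C(=O)O[C@H]2/C=C(/C)C2=CC(=O)[C@](C)(O2)[C@H]1O | intermediate
32 | 8-O-methacrylate 9-alcohol | C=C(C)C(=O)O[C@H]1[C@H]2C(=C)C(=O)O[C@H]2/C=C(/C)C2=CC(=O)[C@](C)(O2)[C@H]1O | intermediate
33 | CNP0365569.3 | C=C(C)C(=O)O[C@H]1[C@H]2C(=C)C(=O)O[C@H]2/C=C(/C)C2=CC(=O)[C@](C)(O2)[C@H]1OC(C)=O | target

## Step count and least certain steps

Total: 21 steps. Longest linear sequence: 21 steps (1 or 2 to 33).

Step 15 (key step). The most likely failures are a fragmentation of the allylic carbonyl oxide with loss of the C1–C10 bond, slow reduction of an intramolecular cross-ozonide, and a transannular aldol condensation of the 1,3,6-triketone (the enolised C2 onto the C6 ketone) before the furanone has closed. All three come from the density of carbonyl groups that the cleavage creates at once. Fallback: from 22 the ring-fusion alkene is dihydroxylated with stoichiometric OsO4 in pyridine (reductive work-up with NaHSO3) to the ditertiary cis-diol F1. Glycol cleavage of F1 with Pb(OAc)4 in CH2Cl2 gives the same triketone without any peroxidic intermediate, and catalytic TsOH closes the furanone, which returns the route at 24.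

Step 17. Poor facial selectivity in the hydride delivery to the macrocyclic enone is the main danger, because the preferred conformation about C6–C7 of the ten-membered ring is not known; some conjugate reduction is a second danger. Fallback: if the hydride enters from the other face, 25 gives the 6-epi hydroxy ester F2. Saponification (LiOH, THF/H2O) leads to the 6-epi hydroxy acid F3, and an intramolecular Mitsunobu lactonisation (PPh3, diisopropyl azodicarboxylate, toluene) closes the lactone with inversion at the allylic C6, which returns the route at 27.

Step 16. Dehydrogenation on the wrong side of the ketone (toward C7 and C11, giving an alkylidene keto ester) or over-oxidation could compete, because IBX acts on whichever enol forms. Fallback: from 24, kinetic enolisation with LiN(SiMe3)2 in the presence of Me3SiCl at −78 °C gives the less substituted silyl enol ether F4, and Saegusa–Ito oxidation of F4 with Pd(OAc)2 in MeCN gives 25.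

Step 20. Unselective acylation of the two secondary hydroxyls, base-induced acyl migration or translocation of the lactone from O6 to O8 may occur, since both hydroxyls are hindered and the C8 hydroxyl is γ to the lactone carbonyl. Fallback: from 31 the diol is converted with MeC(OMe)3 and pyridinium p-toluenesulfonate into the cyclic orthoacetate F5. Mild aqueous acetic acid opens it, expected mainly to the ester of the more hindered oxygen, the 9-acetate 8-alcohol F6. Methacrylation of F6 (methacrylic anhydride, DMAP) then gives 33.

Step 11. Ionisation of the tertiary benzylic C10 alcohol under the acid (solvolysis or loss of configuration), or an unfavourable lactone/ester equilibrium, could lower the efficiency. Fallback: from 17 the lactone is opened without Brønsted acid by Me2AlN(OMe)Me in CH2Cl2 to the Weinreb amide triol F7. Its cis-8,9-diol is protected at once with 2-methoxypropene and pyridinium p-toluenesulfonate to give the acetonide amide F8, and hydrolysis of F8 (KOH, EtOH/H2O, heat) gives 19, which also saves step 12.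

Step 4 (with step 5). Insufficient facial control in the selenenylation would be carried into the wrong C10 configuration, and selenium–metal exchange could compete with addition in step 5. Fallback: from 7, addition of 9 with CeCl3 and dehydration on acidic work-up (TsOH, toluene) gives the 1-methyl-3,4-dihydronaphthalene F9. Buffered mCPBA epoxidation anti to the pseudoaxial C7 chain gives the α-epoxide F10. PhSeNa (from PhSeSePh and NaBH4 in EtOH) opens F10 at C9 to the β-selenide F11, and oxidation with H2O2 and syn-elimination gives 12.

## Further compounds

F1 | step 15 | C1,C6-cis-diol of 22 (both hydroxyls α) | COC(=O)C[C@H]1[C@@]2(O)CC(C)C(=O)C[C@@]2(O)[C@](C)(O)[C@H]2OC(C)(C)O[C@@H]12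
F2 | step 17 | 6-epi hydroxy ester | COC(=O)C[C@H]1[C@H](O)/C=C(/C)C2=CC(=O)[C@](C)(O2)[C@H]2OC(C)(C)O[C@@H]12
F3 | step 17 | 6-epi hydroxy acid | OC(=O)C[C@H]1[C@H](O)/C=C(/C)C2=CC(=O)[C@](C)(O2)[C@H]2OC(C)(C)O[C@@H]12
F4 | step 16 | C6 trimethylsilyl enol ether (C5=C6) of 24 | COC(=O)C[C@H]1C(O[Si](C)(C)C)=CC(C)C2=CC(=O)[C@](C)(O2)[C@H]2OC(C)(C)O[C@@H]12
F5 | step 20 | cyclic 8,9-orthoacetate of 31 | COC1(C)O[C@H]2[C@H]3C(=C)C(=O)O[C@H]3/C=C(/C)C3=CC(=O)[C@](C)(O3)[C@H]2O1
F6 | step 20 | 9-O-acetate 8-alcohol | O[C@H]1[C@H]2C(=C)C(=O)O[C@H]2/C=C(/C)C2=CC(=O)[C@](C)(O2)[C@H]1OC(C)=O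
F7 | step 11 | N-methoxy-N-methyl amide of the 8β,9β,10α-triol | CON(C)C(=O)C[C@@H]1[C@H](O)[C@H](O)[C@@](C)(O)c2cc(OC)c(C)cc12
F8 | step 11 | 8,9-acetonide of F7 | CON(C)C(=O)C[C@@H]1[C@@H]2OC(C)(C)O[C@@H]2[C@@](C)(O)c2cc(OC)c(C)cc12
F9 | step 4 | methyl 2-[(1S)-6-methoxy-4,7-dimethyl-1,2-dihydronaphthalen-1-yl]acetate | COC(=O)C[C@@H]1CC=C(C)c2cc(OC)c(C)cc12
F10 | step 4 | 9,10-α-epoxide of F9 (trans to the C7 chain) | COC(=O)C[C@@H]1C[C@H]2O[C@@]2(C)c2cc(OC)c(C)cc12
F11 | step 4 | β-hydroxy selenide with C9 β-SePh, C10 α-OH and β-CH3 | COC(=O)C[C@@H]1C[C@H]([Se]c3ccccc3)[C@@](C)(O)c2cc(OC)c(C)cc12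
A1 | alternative 1 | exo,exo-dialkenyl 7-oxanorbornane tertiary alcohol (C1 dioxolane, C4 (E)-alkoxyvinyl, C9 (E)-dienyl) | COc1ccc(CO/C=C/[C@]2(C)[C@H]3CC4(OCCO4)[C@](C)(O3)[C@]2(O)/C=C/C(=C)COCc2ccc(OC)cc2)cc1
A2 | alternative 1 | oxygen-bridged cyclodec-4-en-9-one with C6 ether and C7 allyl ether arm | C1[C@@H](C(=C)COCc3ccc(OC)cc3)[C@@H](OCc3ccc(OC)cc3)/C=C(/C)[C@H]2CC3(OCCO3)[C@](C)(O2)C1=O
A3 | alternative 2 | acyclic aldoxime with terminal alkyne, lactone and acetonide | O/N=C/C(C)=C\[C@@H]1OC(=O)C[C@@H]1[C@@H]1OC(C)(C)O[C@@H]1[C@@](C)(O)C#C
A4 | alternative 2 | nitrile oxide derived from A3 | [O-][N+]#C/C(C)=C\[C@@H]1OC(=O)C[C@@H]1[C@@H]1OC(C)(C)O[C@@H]1[C@@](C)(O)C#C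
A5 | alternative 2 | isoxazole-bridged ten-membered lactone | C/C1=C/[C@@H]2OC(=O)C[C@@H]2[C@@H]2OC(C)(C)O[C@@H]2[C@@](C)(O)c2cc1no2
A6 | alternative 3 | thirteen-membered cyclic ether (O8–C13 ether, butenolide, C9 ketone, furanone) | O=C1O[C@@H]2C=C1COCC(=O)[C@@]3(C)OC(=CC3=O)/C(C)=C\2
A7 | alternative 3 | 8-hydroxy-9-oxo methylene lactone macrocycle | O[C@H]1[C@H]2C(=C)C(=O)O[C@H]2/C=C(/C)C2=CC(=O)[C@](C)(O2)C1=O
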